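**Strategy.** The cycloheptene ring is disconnected on both sides of its trisubstituted olefin, at C5–C6 and C7–C8 (azulene numbering: C3 carbinol, C3a/C8a ring fusion, C4 and C8 ester carbons). The feature exploited is that C4 and C8 sit 1,4 across the ring-A fusion bond: a trans-2-acetyl-1-formylcyclopentane (ring A, with C3, C3a and C8a already set) offers C5 as a ketone enolate and C8 as an aldehyde. A Michael/Horner–Wadsworth–Emmons cascade with diethyl prop-1-ynylphosphonate inserts C6(Me)–C7 between them in one operation and closes the seven-membered ring as a 2,4-dienone. Both carbinol centres are then set by substrate control.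

Key step: step 9

Remark: azulene numbering (C1–C3, C3a, C4–C8, C8a) is used for the bicyclic compounds.
Remark: the carbinol carbon of the 1-hydroxyethyl side chain in 6, 7, 8, 10 and 11 is oxidised in step 6; it is carried as an inconsequential epimer mixture and drawn without configuration.
Remark: the chiral ligand of step 1 is taken as the enantiomer that delivers the 3S adduct.

Step 1
Reactants: 1 3-methylcyclopent-2-en-1-one; 2 ethynyl(trimethyl)silane; 3 acetaldehyde
Product: 6 (2S,3S)-2-(1-hydroxyethyl)-3-methyl-3-[1-(trimethylsilyl)ethenyl]cyclopentan-1-one, via alkenylalane 4 (not isolated), via aluminium enolate 5 (not isolated)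
Conditions: 2, iBu2AlH, hexanes, 55 °C; then 1, Cu(OTf)2 (5 mol%), chiral sulfonate-bearing imidazolinium salt (N-heterocyclic carbene precursor, 5 mol%), THF, −78 to −15 °C; then 3, −78 °C; aq. NH4Cl
Reagents that add atoms: ethynyl(trimethyl)silane C#C[Si](C)(C)C; acetaldehyde CC=O
Why: Copper-catalysed enantioselective conjugate addition of the silyl-substituted alkenylaluminium reagent (from hydroalumination of 2) should create the quaternary C3 under ligand control, and the regiodefined aluminium enolate should then undergo aldol addition to acetaldehyde on the face anti to the bulky 1-silylethenyl group, which places the C2 side chain trans to it and cis to the methyl group.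

Step 2
Reactants: 6 (2S,3S)-2-(1-hydroxyethyl)-3-methyl-3-[1-(trimethylsilyl)ethenyl]cyclopentan-1-one
Product: 7 (2S,3S)-2-{1-[(tert-butyldiphenylsilyl)oxy]ethyl}-3-methyl-3-[1-(trimethylsilyl)ethenyl]cyclopentan-1-one
Conditions: tBuPh2SiCl, imidazole, DMF, 23 °C
Reagents that add atoms: tert-butyl(chloro)diphenylsilane CC(C)(C)[Si](Cl)(c1ccccc1)c1ccccc1
Why: Silyl ether formation on the secondary alcohol gives a bulky, non-chelating and acid-stable group that will shield one face of the ketone in step 4; no stereocentre is formed.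

Step 3
Reactants: 7 (2S,3S)-2-{1-[(tert-butyldiphenylsilyl)oxy]ethyl}-3-methyl-3-[1-(trimethylsilyl)ethenyl]cyclopentan-1-one
Product: 8 (2S,3R)-2-{1-[(tert-butyldiphenylsilyl)oxy]ethyl}-3-ethenyl-3-methylcyclopentan-1-one
Conditions: CF3CO2H, CH2Cl2, 0 °C
Reagents that add atoms: none
Why: Acid-mediated protodesilylation of the vinylsilane (electrophilic ipso substitution at the silicon-bearing carbon) should unmask the vinyl group once its bulk has done its work, while the tert-butyldiphenylsilyl ether survives and the short exposure at 0 °C should leave the ketone α-centre C2 untouched.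

Step 4
Reactants: 8 (2S,3R)-2-{1-[(tert-butyldiphenylsilyl)oxy]ethyl}-3-ethenyl-3-methylcyclopentan-1-one; 9 isopropylmagnesium chloride
Product: 10 (1R,2S,3R)-2-{1-[(tert-butyldiphenylsilyl)oxy]ethyl}-3-ethenyl-3-methyl-1-(propan-2-yl)cyclopentan-1-ol
Conditions: iPrMgCl, CeCl3, THF, −78 to 0 °C; aq. NH4Cl
Reagents that add atoms: isopropylmagnesium chloride CC(C)[Mg]Cl
Why: Organocerium 1,2-addition suppresses enolisation and reduction of the hindered ketone, and the isopropyl group should enter anti to the large α-substituent at C2 (and anti to the pseudo-axial C3 methyl), which sets C1 with the hydroxyl cis to the side chain and the methyl group.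

Step 5
Reactants: 10 (1R,2S,3R)-2-{1-[(tert-butyldiphenylsilyl)oxy]ethyl}-3-ethenyl-3-methyl-1-(propan-2-yl)cyclopentan-1-ol
Product: 11 (1R,2S,3R)-3-ethenyl-2-(1-hydroxyethyl)-3-methyl-1-(propan-2-yl)cyclopentan-1-ol
Conditions: Bu4NF, THF, 23 °C
Reagents that add atoms: none
Why: Fluoride-mediated desilylation frees the secondary alcohol without touching any stereocentre.

Step 6
Reactants: 11 (1R,2S,3R)-3-ethenyl-2-(1-hydroxyethyl)-3-methyl-1-(propan-2-yl)cyclopentan-1-ol
Product: 12 1-[(1R,2R,5R)-2-ethenyl-5-hydroxy-2-methyl-5-(propan-2-yl)cyclopentyl]ethan-1-one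
Conditions: Dess–Martin periodinane, NaHCO3, CH2Cl2, 0 to 23 °C
Reagents that add atoms: none
Why: Dess–Martin oxidation converts only the secondary alcohol (the tertiary one is inert) into the methyl ketone and removes the undefined carbinol centre; the acetyl group already sits anti to both the isopropyl and the vinyl group, the thermodynamically preferred arrangement, so the α-centre is not at risk.

Step 7
Reactants: 12 1-[(1R,2R,5R)-2-ethenyl-5-hydroxy-2-methyl-5-(propan-2-yl)cyclopentyl]ethan-1-one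
Product: 13 1-[(1R,2R,5R)-2-ethenyl-2-methyl-5-(propan-2-yl)-5-[(triethylsilyl)oxy]cyclopentyl]ethan-1-one
Conditions: Et3SiOTf, 2,6-lutidine, CH2Cl2, −78 °C
Reagents that add atoms: triethylsilyl trifluoromethanesulfonate CC[Si](CC)(CC)OS(=O)(=O)C(F)(F)F
Why: Silylation of the tertiary alcohol with a silyl triflate and a hindered pyridine base at −78 °C (where the methyl ketone is not enolised) blocks retro-aldol cleavage in the basic key step.

Step 8
Reactants: 13 1-[(1R,2R,5R)-2-ethenyl-2-methyl-5-(propan-2-yl)-5-[(triethylsilyl)oxy]cyclopentyl]ethan-1-one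
Product: 14 (1S,2R,3R)-2-acetyl-1-methyl-3-(propan-2-yl)-3-[(triethylsilyl)oxy]cyclopentane-1-carbaldehyde
Conditions: O3, CH2Cl2, −78 °C; then PPh3, −78 to 23 °C
Reagents that add atoms: ozone [O-][O+]=O
Why: Ozonolysis with reductive work-up cleaves the only olefin to the neopentylic aldehyde, which cannot enolise.

Step 9
Reactants: 14 (1S,2R,3R)-2-acetyl-1-methyl-3-(propan-2-yl)-3-[(triethylsilyl)oxy]cyclopentane-1-carbaldehyde; 15 diethyl prop-1-yn-1-ylphosphonate
Product: 18 (3R,3aR,8aR)-6,8a-dimethyl-3-(propan-2-yl)-3-[(triethylsilyl)oxy]-2,3,3a,8a-tetrahydroazulen-4(1H)-one, via potassium enolate 16 (not isolated), via phosphonodienolate 17 (not isolated)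
Conditions: KN(SiMe3)2, THF, −78 °C; then 15, −78 to 23 °C
Reagents that add atoms: diethyl prop-1-yn-1-ylphosphonate CC#CP(=O)(OCC)OCC
Why: Proposed new method: the kinetic potassium enolate of the methyl ketone (C5 of 18) adds to the β-carbon of the alkynylphosphonate (C6, which carries the methyl), the α-phosphonovinyl anion so formed is quenched internally by the now doubly activated C5–H to give the phosphonate-stabilised dienolate 17, and 17 attacks the C8 aldehyde through C7 with syn-elimination of diethyl phosphate, so that C5–C6 and C7–C8 are made in one flask. The closest known reaction types are conjugate additions of stabilised carbanions to 1-alkynylphosphonates, tandem Michael/intramolecular Horner–Wadsworth–Emmons annulations of enolates with vinylphosphonates, and α-selective olefinations of γ-deprotonated 4-phosphonocrotonates. The seven-membered ring closes by a 7-exo-trig addition of C7 to the aldehyde carbonyl, and the ring enforces the cis geometry of both new double bonds. No stereocentre is created; C3a, the only epimerisable centre, is flanked by two quaternary carbons, is not deprotonated under kinetic conditions and already holds the thermodynamically preferred configuration (acyl anti to isopropyl). The step needs intermolecular Michael addition to win over intramolecular aldol or olefination between C5 and C8, which the trans arrangement of the two side chains on ring A secures, since a ring between them would be a strained trans-fused bicyclo[3.3.0]octane.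

Step 10
Reactants: 18 (3R,3aR,8aR)-6,8a-dimethyl-3-(propan-2-yl)-3-[(triethylsilyl)oxy]-2,3,3a,8a-tetrahydroazulen-4(1H)-one
Product: 19 (3R,3aR,7R,8S,8aS)-7,8-epoxy-6,8a-dimethyl-3-(propan-2-yl)-3-[(triethylsilyl)oxy]-2,3,3a,7,8,8a-hexahydroazulen-4(1H)-one
Conditions: mCPBA, NaHCO3, CH2Cl2, 0 °C
Reagents that add atoms: 3-chloroperbenzoic acid OOC(=O)c1cccc(Cl)c1
Why: Prilezhaev epoxidation should take place at the distal, more electron-rich C7=C8 bond of the dienone and from the face anti to the angular C8a methyl group, which sets C7 and C8 with the oxygen on the side of H-3a.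

Step 11
Reactants: 19 (3R,3aR,7R,8S,8aS)-7,8-epoxy-6,8a-dimethyl-3-(propan-2-yl)-3-[(triethylsilyl)oxy]-2,3,3a,7,8,8a-hexahydroazulen-4(1H)-one
Product: 20 (3R,3aR,8R,8aS)-8-hydroxy-6,8a-dimethyl-3-(propan-2-yl)-3-[(triethylsilyl)oxy]-2,3,3a,5,8,8a-hexahydroazulen-4(1H)-one
Conditions: SmI2 (2.2 equiv), THF/MeOH, −78 °C
Reagents that add atoms: none
Why: Two single-electron transfers from SmI2 to the vinylogous epoxy ketone open the C7–O bond (reductive opening of a γ,δ-epoxy enone) to a samarium dienolate that methanol protonates kinetically at the α-carbon C5, giving the β,γ-unsaturated ketone with the C8–O bond and hence the C8 configuration untouched.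

Step 12
Reactants: 20 (3R,3aR,8R,8aS)-8-hydroxy-6,8a-dimethyl-3-(propan-2-yl)-3-[(triethylsilyl)oxy]-2,3,3a,5,8,8a-hexahydroazulen-4(1H)-one
Product: 21 (3R,3aR,8R,8aS)-3,8-dihydroxy-6,8a-dimethyl-3-(propan-2-yl)-2,3,3a,5,8,8a-hexahydroazulen-4(1H)-one
Conditions: HF·pyridine, pyridine, THF, 0 °C
Reagents that add atoms: none
Why: Buffered fluoride desilylation frees the tertiary alcohol under slightly acidic conditions that should neither move the C6=C7 bond into conjugation nor trigger retro-aldol cleavage.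

Step 13
Reactants: 21 (3R,3aR,8R,8aS)-3,8-dihydroxy-6,8a-dimethyl-3-(propan-2-yl)-2,3,3a,5,8,8a-hexahydroazulen-4(1H)-one
Product: 22 (3R,3aS,4S,8R,8aS)-6,8a-dimethyl-3-(propan-2-yl)-1,2,3,3a,4,5,8,8a-octahydroazulene-3,4,8-triol
Conditions: Me4NBH(OAc)3, MeCN/AcOH, −30 °C
Reagents that add atoms: none
Why: Saksena–Evans reduction: the tertiary C3 hydroxyl exchanges onto boron and delivers hydride intramolecularly to the face of the C4 ketone on which C3 is attached, which should give the 1,3-anti diol with the 4S configuration.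

Step 14
Reactants: 22 (3R,3aS,4S,8R,8aS)-6,8a-dimethyl-3-(propan-2-yl)-1,2,3,3a,4,5,8,8a-octahydroazulene-3,4,8-triol; 23 (2Z)-2-methylbut-2-enoic acid
Product: 25 (3R,3aS,4S,8R,8aS)-3-hydroxy-6,8a-dimethyl-3-(propan-2-yl)-1,2,3,3a,4,5,8,8a-octahydroazulene-4,8-diyl bis[(2Z)-2-methylbut-2-enoate] (CNP0183261.1), via mixed anhydride 24 (not isolated)
Conditions: 23, 2,4,6-trichlorobenzoyl chloride, Et3N, toluene, 23 °C; then 22, toluene, 80 °C
Reagents that add atoms: (2Z)-2-methylbut-2-enoic acid C/C=C(/C)C(=O)O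
Why: Yamaguchi esterification through the mixed 2,4,6-trichlorobenzoic anhydride without a nucleophilic catalyst should acylate both secondary alcohols with retention and without Z-to-E isomerisation of the 2-methylbut-2-enoyl group, while the tertiary C3 alcohol is too hindered to react.

**Compound list**

1 | 3-methylcyclopent-2-en-1-one | CC1=CC(=O)CC1 | starting material
2 | ethynyl(trimethyl)silane | C#C[Si](C)(C)C | starting material
3 | acetaldehyde | CC=O | starting material
4 | bis(2-methylpropyl)[1-(trimethylsilyl)ethenyl]alumane | C=C([Si](C)(C)C)[Al](CC(C)C)CC(C)C | intermediate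
5 | bis(2-methylpropyl)aluminium (S)-3-methyl-3-[1-(trimethylsilyl)ethenyl]cyclopent-1-en-1-olate | C=C([Si](C)(C)C)[C@@]1(C)CCC(O[Al](CC(C)C)CC(C)C)=C1 | intermediate
6 | (2S,3S)-2-(1-hydroxyethyl)-3-methyl-3-[1-(trimethylsilyl)ethenyl]cyclopentan-1-one (carbinol epimers) | C=C([Si](C)(C)C)[C@@]1(C)CCC(=O)[C@@H]1C(C)O | intermediate
7 | (2S,3S)-2-{1-[(tert-butyldiphenylsilyl)oxy]ethyl}-3-methyl-3-[1-(trimethylsilyl)ethenyl]cyclopentan-1-one | C=C([Si](C)(C)C)[C@@]1(C)CCC(=O)[C@@H]1C(C)O[Si](c2ccccc2)(c3ccccc3)C(C)(C)C | intermediate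
8 | (2S,3R)-2-{1-[(tert-butyldiphenylsilyl)oxy]ethyl}-3-ethenyl-3-methylcyclopentan-1-one | C=C[C@@]1(C)CCC(=O)[C@@H]1C(C)O[Si](c2ccccc2)(c3ccccc3)C(C)(C)C | intermediate
9 | isopropylmagnesium chloride | CC(C)[Mg]Cl | starting material
10 | (1R,2S,3R)-2-{1-[(tert-butyldiphenylsilyl)oxy]ethyl}-3-ethenyl-3-methyl-1-(propan-2-yl)cyclopentan-1-ol | C=C[C@@]1(C)CC[C@@](O)(C(C)C)[C@@H]1C(C)O[Si](c2ccccc2)(c3ccccc3)C(C)(C)C | intermediate
11 | (1R,2S,3R)-3-ethenyl-2-(1-hydroxyethyl)-3-methyl-1-(propan-2-yl)cyclopentan-1-ol | C=C[C@@]1(C)CC[C@@](O)(C(C)C)[C@@H]1C(C)O | intermediate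
12 | 1-[(1R,2R,5R)-2-ethenyl-5-hydroxy-2-methyl-5-(propan-2-yl)cyclopentyl]ethan-1-one | C=C[C@@]1(C)CC[C@@](O)(C(C)C)[C@@H]1C(C)=O | intermediate
13 | 1-[(1R,2R,5R)-2-ethenyl-2-methyl-5-(propan-2-yl)-5-[(triethylsilyl)oxy]cyclopentyl]ethan-1-one | C=C[C@@]1(C)CC[C@@](O[Si](CC)(CC)CC)(C(C)C)[C@@H]1C(C)=O | intermediate
14 | (1S,2R,3R)-2-acetyl-1-methyl-3-(propan-2-yl)-3-[(triethylsilyl)oxy]cyclopentane-1-carbaldehyde | O=C[C@@]1(C)CC[C@@](O[Si](CC)(CC)CC)(C(C)C)[C@@H]1C(C)=O | intermediate
15 | diethyl prop-1-yn-1-ylphosphonate | CC#CP(=O)(OCC)OCC | starting material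
16 | potassium enolate of 14, deprotonated at the acetyl methyl group (ring stereocentres as in 14) | O=C[C@@]1(C)CC[C@@](O[Si](CC)(CC)CC)(C(C)C)[C@@H]1C(=C)[O-].[K+] | intermediate
17 | potassium dienolate from addition of 16 to C2 of 15: diethyl [2-methyl-4-oxido-4-(ring A)buta-1,3-dienyl]phosphonate (ring stereocentres as in 14) | O=C[C@@]1(C)CC[C@@](O[Si](CC)(CC)CC)(C(C)C)[C@@H]1C([O-])=CC(C)=CP(=O)(OCC)OCC.[K+] | intermediate
18 | (3R,3aR,8aR)-6,8a-dimethyl-3-(propan-2-yl)-3-[(triethylsilyl)oxy]-2,3,3a,8a-tetrahydroazulen-4(1H)-one | O=C1C=C(C)C=C[C@@]2(C)CC[C@@](O[Si](CC)(CC)CC)(C(C)C)[C@H]12 | intermediate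
19 | (3R,3aR,7R,8S,8aS)-7,8-epoxy-6,8a-dimethyl-3-(propan-2-yl)-3-[(triethylsilyl)oxy]-2,3,3a,7,8,8a-hexahydroazulen-4(1H)-one | O=C1C=C(C)[C@H]3O[C@H]3[C@@]2(C)CC[C@@](O[Si](CC)(CC)CC)(C(C)C)[C@H]12 | intermediate
20 | (3R,3aR,8R,8aS)-8-hydroxy-6,8a-dimethyl-3-(propan-2-yl)-3-[(triethylsilyl)oxy]-2,3,3a,5,8,8a-hexahydroazulen-4(1H)-one | O=C1CC(C)=C[C@@H](O)[C@@]2(C)CC[C@@](O[Si](CC)(CC)CC)(C(C)C)[C@H]12 | intermediate
21 | (3R,3aR,8R,8aS)-3,8-dihydroxy-6,8a-dimethyl-3-(propan-2-yl)-2,3,3a,5,8,8a-hexahydroazulen-4(1H)-one | O=C1CC(C)=C[C@@H](O)[C@@]2(C)CC[C@@](O)(C(C)C)[C@H]12 | intermediate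
22 | (3R,3aS,4S,8R,8aS)-6,8a-dimethyl-3-(propan-2-yl)-1,2,3,3a,4,5,8,8a-octahydroazulene-3,4,8-triol | O[C@H]1CC(C)=C[C@@H](O)[C@@]2(C)CC[C@@](O)(C(C)C)[C@H]12 | intermediate
23 | (2Z)-2-methylbut-2-enoic acid (angelic acid) | C/C=C(/C)C(=O)O | starting material
24 | (2Z)-2-methylbut-2-enoic 2,4,6-trichlorobenzoic anhydride | C/C=C(/C)C(=O)OC(=O)c1c(Cl)cc(Cl)cc1Cl | intermediate
25 | (3R,3aS,4S,8R,8aS)-3-hydroxy-6,8a-dimethyl-3-(propan-2-yl)-1,2,3,3a,4,5,8,8a-octahydroazulene-4,8-diyl bis[(2Z)-2-methylbut-2-enoate] (CNP0183261.1) | C/C=C(/C)C(=O)O[C@H]1CC(C)=C[C@@H](OC(=O)/C(C)=C\C)[C@@]2(C)CC[C@@](O)(C(C)C)[C@H]12 | target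

**Totals.** Total step count: 14. Longest linear sequence: 14 steps (1 to 25).

**Steps most likely to fail**

Step 9 (proposed new method). The conjugate addition may be outrun by proton transfer from the propynylphosphonate to the enolate (propargyl–allenyl isomerisation and oligomerisation of the acceptor), or the delocalised phosphonate anion may fail to close the seven-membered ring. The fallback uses known chemistry, sets out from 13 and comes back at 18. The cerium enolate of 13 (LiN(iPr)2, THF, −78 °C; then CeCl3) should add 1,2 to but-3-en-2-one to give 1-[(1R,2R,5R)-2-ethenyl-2-methyl-5-(propan-2-yl)-5-[(triethylsilyl)oxy]cyclopentyl]-3-hydroxy-3-methylpent-4-en-1-one F1. Ring-closing metathesis with the second-generation Grubbs catalyst (H2IMes)(PCy3)Cl2Ru=CHPh (CH2Cl2, 40 °C) should join the two vinyl groups into the C7=C8 olefin of (3R,3aR,8aR)-6-hydroxy-6,8a-dimethyl-3-(propan-2-yl)-3-[(triethylsilyl)oxy]-2,3,3a,5,6,8a-hexahydroazulen-4(1H)-one F2. Dehydration of this tertiary β-hydroxy ketone (MsCl, Et3N; then DBU) should give dienone 18.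

Step 1. The aluminium enolate may be too poor an aldol donor, so that proton quench or retro-aldol on work-up erodes the regiodefined trapping and the trans selectivity. The fallback sets out from 1 and comes back at 6, and it separates the conjugate addition from the aldol. The copper-catalysed addition of 4 to 1 is quenched with acetic anhydride to give (S)-3-methyl-3-[1-(trimethylsilyl)ethenyl]cyclopent-1-en-1-yl acetate F3. MeLi then cleaves F3 to the regiodefined lithium enolate, ZnCl2 converts it into the zinc enolate, and aldol addition to acetaldehyde at −78 °C should give 6.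

Step 14. Isomerisation of the (Z)-2-methylbut-2-enoyl unit to the E isomer during acylation, or incomplete acylation of the neopentylic C8 alcohol, may occur. The fallback sets out from 22 and comes back at 25, and it builds the Z olefins after the ester bonds. Esterification of 22 with 2-[bis(2,2,2-trifluoroethoxy)phosphoryl]propanoic acid (DCC, DMAP, CH2Cl2) should give (3R,3aS,4S,8R,8aS)-3-hydroxy-6,8a-dimethyl-3-(propan-2-yl)-1,2,3,3a,4,5,8,8a-octahydroazulene-4,8-diyl bis{2-[bis(2,2,2-trifluoroethoxy)phosphoryl]propanoate} F4. A double Still–Gennari olefination of F4 with acetaldehyde (KN(SiMe3)2, 18-crown-6, THF, −78 °C) should then give 25.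

**Further compounds**

F1 | step 9 | 1-[(1R,2R,5R)-2-ethenyl-2-methyl-5-(propan-2-yl)-5-[(triethylsilyl)oxy]cyclopentyl]-3-hydroxy-3-methylpent-4-en-1-one (carbinol epimers) | C=C[C@@]1(C)CC[C@@](O[Si](CC)(CC)CC)(C(C)C)[C@@H]1C(=O)CC(C)(O)C=C
F2 | step 9 | (3R,3aR,8aR)-6-hydroxy-6,8a-dimethyl-3-(propan-2-yl)-3-[(triethylsilyl)oxy]-2,3,3a,5,6,8a-hexahydroazulen-4(1H)-one (C6 epimers) | O=C1CC(C)(O)C=C[C@@]2(C)CC[C@@](O[Si](CC)(CC)CC)(C(C)C)[C@H]12
F3 | step 1 | (S)-3-methyl-3-[1-(trimethylsilyl)ethenyl]cyclopent-1-en-1-yl acetate | C=C([Si](C)(C)C)[C@@]1(C)CCC(OC(C)=O)=C1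
F4 | step 14 | (3R,3aS,4S,8R,8aS)-3-hydroxy-6,8a-dimethyl-3-(propan-2-yl)-1,2,3,3a,4,5,8,8a-octahydroazulene-4,8-diyl bis{2-[bis(2,2,2-trifluoroethoxy)phosphoryl]propanoate} | CC(C(=O)O[C@H]1CC(C)=C[C@@H](OC(=O)C(C)P(=O)(OCC(F)(F)F)OCC(F)(F)F)[C@@]2(C)CC[C@@](O)(C(C)C)[C@H]12)P(=O)(OCC(F)(F)F)OCC(F)(F)F
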